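## Structural features

Vitedoin A is a 1-aryl-1,2-dihydronaphthalene lignan in which benzo ring A (C4a to C8a, OH on C7, OMe on C8) is fused to a partly saturated ring B (C1 and C2 sp3, C3=C4), and C1 carries a 4-hydroxy-3-methoxyphenyl ring. The two stereocentres are neighbours: C1 (S, a diaryl methine) and C2 (R, bearing the C9 hydroxymethyl group), with aryl and hydroxymethyl trans on ring B. C3 carries the C10 formyl group, so ring A, C4=C3 and C10=O form one conjugated styryl enal. The fragile points are the dihydronaphthalene, which is two hydrogens away from a naphthalene whose formation would erase both stereocentres, the electrophilic enal, the two oxidisable phenols, the doubly benzylic C1–H, and the C9–OH, which can close a lactol onto C10. The real difficulty is the crowded C1: it sits on C8a, which is flanked by C8–OMe and C4a, so ring A is contiguously tetrasubstituted and the trans C1/C2 diad has to be set in absolute terms next to it, while C9 and C10 must end at different oxidation levels. The key step exploits the unit ring A–C4H=C3–C10=O. Read backwards, it is the metathesis product of a ring A formyl group (C4=O) and an oxygen-polarised alkyne C3≡C10–O, so ring B, the alkene and C10 at the carboxyl level can all arise in one isomerisation.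

## Logic of the disconnections

**27 back to 24.** The three benzyl C–O bonds are cut last (27 from 26), because free phenols and a free C9–OH would not survive the organometallic steps. C10 is then walked back from the aldehyde level (26) through the alcohol level (25) to the silyl carboxylate of 24, which is the oxidation level the ring-forming step delivers. Nothing is simplified in the skeleton; the demand is a clean 1,2-reduction, an oxidation that touches only the allylic alcohol, and a debenzylation that spares the enal, the methyl ethers and the ring B alkene.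

**24 back to 22.** The C3=C4 double bond is cut completely, returning oxygen to C4 as a formyl group and a triple bond to C3≡C10 with the silyloxy group on C10. This is the cut because the forward reaction is an isomerisation that closes ring B and places the alkene and C10 without any redox change. The gain is the loss of ring B and of the trisubstituted alkene, with C1 and C2 untouched. The demand is that the activated ynol ether reacts with the formyl group and not with the pendant arene or water.

**22 back to 17 and 18.** A formyl group cannot coexist with ynolate chemistry, so it is carried as the dimethyl acetal (21). The C3≡C10–O unit is traced to the ester carbon of 17 (C10) plus one carbon from 18 (C3, inserted between C2 and C10). The gain is that the sensitive siloxyalkyne becomes a plain α-branched ester. The demands are that acetal hydrolysis outruns protonation of the ynol ether and that C2 keeps its configuration during the 1,2-shift.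

**17 back to 12.** After two acyl-transfer steps (17 from 16 from 14), the C2–C9 bond is cut as an enolate alkylation under auxiliary control. This removes the C2 stereocentre. It demands a Z-enolate, attack anti to the auxiliary benzyl group, and a base-only protocol, because a strong Lewis acid would ionise the acetal.

**12 back to 8 and 10.** The bond from C1 to the pendant aryl ring is cut as a conjugate arylation (through 11). Ring A is kept on the acceptor for two reasons: a ring A nucleophile would be doubly ortho-substituted, and with the roles reversed one auxiliary would steer its two steps to the cis diad. With ring A on the acceptor, both steps from the (R)-auxiliary converge on the trans (1S,2R) array. The gain is an enoyl imide without a carbon stereocentre in its acyl part and a simple aryl bromide; the demand is facial selectivity at a hindered β-carbon.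

**8 back to 4 and 7; 7 back to 5 and 6.** The C1=C2 alkene is cut by olefination into 4 and 7, and 7 comes from 5 and 6 by N-acylation. This installs the auxiliary and both carbons C2 and C10 in one convergent step; the demand is E geometry.

**4 back to 1; 10 back to 9.** The C8a–C1 bond is cut as a formylation at the ring position lying between the methoxy group and the acetal of 2, and 2 comes from 1 by acetalisation. All of ring A then derives from one purchased aldehyde. The demand is metalation at the doubly flanked site and not at the benzylic CH2 of the ether. 10 is the benzyl ether of 9.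

## Other disconnections considered

**Alternative 1:** The cut goes through ring A itself: C4a–C8a and C7–C8 are disconnected, leaving a 2-furyl group on C4 and a methoxyalkyne C8a≡C8 on C1 in precursor A2. The forward step is an intramolecular furan–alkyne [4+2] addition, then opening of the oxygen bridge at C4a and loss of the C7 proton, to give A1.
- In favour: two rings and two C–C bonds form at once; the C7 phenol appears free and already distinguished from C8–OMe; no metalation of a crowded arene is needed. On these structural points it is better than the chosen plan, and A1 is closer to the target than 24 because C10 is already an aldehyde.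
- Against: furan and ynol ether are both electron-rich, so a thermal cycloaddition has little polar driving force. Carbophilic metal catalysis would be needed, and its stepwise pathways can relocate the hydroxyl group. A2 must already hold the trans diad, a geometrically defined enal and a base-made ynol ether, and its C1–H is benzylic and propargylic, hence configurationally at risk.
- Comparison: on mechanism the chosen metathesis is regiochemically unambiguous where this one is not. On step economy the two are about equal, since the stereodiad must be made beforehand in both.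

**Alternative 2:** The cut is C1–C2. The precursor is the diaryldiazomethane A4, whose benzo ring also carries an E-arylidene butyrolactone. With Rh2(S-PTAD)4, a chiral dirhodium tetracarboxylate, A4 would give a donor/donor rhodium carbene at C1. Insertion into the allylic C2–H bond closes ring B and sets both stereocentres, giving lactone A3.
- In favour: A4 is achiral, both centres form catalytically in the ring-closing step, no auxiliary is needed, and C9/C10 are already differentiated as the two lactone carbons of A3. Reduction, allylic oxidation and desilylation would finish the synthesis. On step economy this is clearly better than the chosen plan.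
- Against: the desired insertion closes a six-membered ring, whereas such carbenes prefer five-membered closure. In A4 the C8 methoxy C–H bonds offer exactly that competing path (to a dihydrobenzofuran). The target C–H is allylic but β to a carbonyl and thus electronically deactivated. The catalyst must also tell apart two similar electron-rich aryl groups at C1.
- Comparison: on structure the fit is equal; on mechanism the chosen plan is safer because its selectivity is fixed by polarity and ring size and not by catalyst discrimination among C–H bonds.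

**Alternative 3:** The cuts are C1–C2 and C3=C4. The quinone methide aldehyde A6 would react with succinaldehyde A7 under a diarylprolinol silyl ether: enamine 1,6-addition through C2, then aldol condensation of the second aldehyde through C3 with the ring A formyl group, giving dialdehyde A5.
- In favour: it is by far the shortest; both stereocentres, ring B and the enal arise in one organocatalytic operation with the pendant phenol free. C2 is α to an aldehyde, so the trans diad is also the thermodynamic one. On step and redox economy it is better than the chosen plan.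
- Against: A6 lacks the bulky flanking groups that make such quinone methides isolable and would have to be generated in situ. Its electrophilic carbon is shielded by a doubly ortho-substituted aryl group. The enamine may add to the formyl group first, and A7 self-condenses readily. A5 then requires reduction of the saturated C9 aldehyde in the presence of the enal, next to an epimerisable C2.
- Comparison: on structure it maps equally well; on mechanism, enantiocontrol at a diaryl methine from a transient quinone methide is much less secure than auxiliary control.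

Key step: step 12

Remark on starting material: 4-(benzyloxy)-3-methoxybenzaldehyde (O-benzylvanillin) is a catalogue compound and is used as purchased; made from vanillin (BnBr, K2CO3) it would add one step.

Remark on the auxiliary: with the chelated s-cis enoyl imide and the chelated Z-enolate both reacting anti to the C4 benzyl group, the (R)-auxiliary is the one that gives 1S and 2R. The (S)-auxiliary would give the enantiomer.

Remark on numbering: atom labels C1 to C10 follow the target in all intermediates.

## Route

**Step 1**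
Reactants: 1 4-(benzyloxy)-3-methoxybenzaldehyde
Product: 2 1-(benzyloxy)-4-(dimethoxymethyl)-2-methoxybenzene
Conditions: HC(OMe)3, MeOH, p-TsOH·H2O (1 mol %), rt; Et3N quench
Reagents that add atoms: trimethyl orthoformate COC(OC)OC; methanol CO
Why: Acid-catalysed acetalisation driven by the orthoformate as water scavenger. The dimethyl acetal masks C4 against all organometallic steps, helps direct the metalation of step 2, and is the acetal type that hydrolyses fastest when the mask must later come off beside the siloxyalkyne.

**Step 2**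
Reactants: 2 1-(benzyloxy)-4-(dimethoxymethyl)-2-methoxybenzene
Product: 4 3-(benzyloxy)-6-(dimethoxymethyl)-2-methoxybenzaldehyde, via aryllithium 3 (not isolated)
Conditions: n-BuLi, THF, −78 → −20 °C; DMF, −78 °C → rt; H2O
Reagents that add atoms: N,N-dimethylformamide CN(C)C=O
Why: Directed ortho-metalation: the ring position between the methoxy group and the acetal is activated by both, so lithiation there should outrun metalation at the benzylic CH2 of the ether at low temperature. Formylation of the aryllithium with DMF makes the C8a–C1 bond.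

**Step 3**
Reactants: 5 (R)-4-benzyl-2-oxazolidinone; 6 2-(diethoxyphosphoryl)acetic acid
Product: 7 (R)-4-benzyl-3-[2-(diethoxyphosphoryl)acetyl]oxazolidin-2-one
Conditions: 6, t-BuCOCl, Et3N, THF, −20 °C; then 5, LiCl, −20 °C → rt
Reagents that add atoms: none
Why: N-Acylation of the oxazolidinone through the mixed pivalic anhydride, with LiCl/Et3N making the carbamate nitrogen nucleophilic enough, gives the chiral phosphonate in one operation.

**Step 4**
Reactants: 4 3-(benzyloxy)-6-(dimethoxymethyl)-2-methoxybenzaldehyde; 7 (R)-4-benzyl-3-[2-(diethoxyphosphoryl)acetyl]oxazolidin-2-one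
Product: 8 (R)-4-benzyl-3-{(E)-3-[3-(benzyloxy)-6-(dimethoxymethyl)-2-methoxyphenyl]acryloyl}oxazolidin-2-one
Conditions: LiCl, i-Pr2NEt, MeCN, rt
Reagents that add atoms: none
Why: Horner–Wadsworth–Emmons olefination under mild LiCl/amine (Masamune–Roush) conditions gives the E-enoyl imide. The non-enolisable aldehyde, the acetal and the imide tolerate the weak base.

**Step 5**
Reactants: 9 4-bromo-2-methoxyphenol
Product: 10 1-(benzyloxy)-4-bromo-2-methoxybenzene
Conditions: BnBr, K2CO3, DMF, rt
Reagents that add atoms: benzyl bromide BrCc1ccccc1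
Why: Williamson etherification; the benzyl ether survives Grignard formation and every later base.

**Step 6**
Reactants: 10 1-(benzyloxy)-4-bromo-2-methoxybenzene; 8 (R)-4-benzyl-3-{(E)-3-[3-(benzyloxy)-6-(dimethoxymethyl)-2-methoxyphenyl]acryloyl}oxazolidin-2-one
Product: 12 (R)-4-benzyl-3-{(S)-3-[3-(benzyloxy)-6-(dimethoxymethyl)-2-methoxyphenyl]-3-[4-(benzyloxy)-3-methoxyphenyl]propanoyl}oxazolidin-2-one, via Grignard reagent 11 (not isolated)
Conditions: 10, Mg, THF, 40 °C; CuBr·SMe2, THF/Me2S, −40 °C; 8, −40 → 0 °C; aq. NH4Cl
Reagents that add atoms: none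
Why: Copper-mediated conjugate arylation of a chiral N-enoyl oxazolidinone. The magnesium-chelated s-cis imide exposes the Cβ face anti to the C4 benzyl group, so with the (R)-auxiliary the pendant aryl adds to give C1 as S (ring A, pendant aryl, C2 counter-clockwise with H to the rear).

**Step 7**
Reactants: 12 (R)-4-benzyl-3-{(S)-3-[3-(benzyloxy)-6-(dimethoxymethyl)-2-methoxyphenyl]-3-[4-(benzyloxy)-3-methoxyphenyl]propanoyl}oxazolidin-2-one
Product: 14 (R)-4-benzyl-3-{(2S,3S)-2-[(benzyloxy)methyl]-3-[3-(benzyloxy)-6-(dimethoxymethyl)-2-methoxyphenyl]-3-[4-(benzyloxy)-3-methoxyphenyl]propanoyl}oxazolidin-2-one, via sodium enolate 13 (not isolated)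
Conditions: NaN(SiMe3)2, THF, −78 °C; BnOCH2Cl, −78 → −40 °C
Reagents that add atoms: benzyl chloromethyl ether ClCOCc1ccccc1
Why: Auxiliary-controlled alkylation of the chelated Z-sodium enolate (Evans alkylation). The electrophile comes in anti to the auxiliary benzyl group, which sets C2 (2S in the imide, R in target numbering) and places C9 trans to the pendant aryl on the later ring B. A sodium enolate is used because a TiCl4 enolate would ionise the acetal.

**Step 8**
Reactants: 14 (R)-4-benzyl-3-{(2S,3S)-2-[(benzyloxy)methyl]-3-[3-(benzyloxy)-6-(dimethoxymethyl)-2-methoxyphenyl]-3-[4-(benzyloxy)-3-methoxyphenyl]propanoyl}oxazolidin-2-one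
Product: 16 (2S,3S)-2-[(benzyloxy)methyl]-3-[3-(benzyloxy)-6-(dimethoxymethyl)-2-methoxyphenyl]-3-[4-(benzyloxy)-3-methoxyphenyl]propanoic acid, via peroxy acid 15 (not isolated)
Conditions: LiOH, H2O2, THF/H2O, 0 °C; Na2SO3; AcOH to pH 5
Reagents that add atoms: hydrogen peroxide OO
Why: Hydroperoxide attacks the exocyclic imide carbonyl selectively even in α,β-branched cases and is too weakly basic to epimerise C2 or eliminate benzyloxide. Sulfite reduces the peroxy acid, and the acetic acid work-up keeps the pH where the acetal survives.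

**Step 9**
Reactants: 16 (2S,3S)-2-[(benzyloxy)methyl]-3-[3-(benzyloxy)-6-(dimethoxymethyl)-2-methoxyphenyl]-3-[4-(benzyloxy)-3-methoxyphenyl]propanoic acid
Product: 17 methyl (2S,3S)-2-[(benzyloxy)methyl]-3-[3-(benzyloxy)-6-(dimethoxymethyl)-2-methoxyphenyl]-3-[4-(benzyloxy)-3-methoxyphenyl]propanoate
Conditions: Me3SiCHN2, PhMe/MeOH, 0 °C
Reagents that add atoms: (trimethylsilyl)diazomethane C[Si](C)(C)C=[N+]=[N-]
Why: O-Methylation of the acid by the diazoalkane in methanol is neutral, so neither the acetal (which can only exchange with methanol degenerately) nor the C2–H/β-benzyloxy array is at risk.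

**Step 10**
Reactants: 17 methyl (2S,3S)-2-[(benzyloxy)methyl]-3-[3-(benzyloxy)-6-(dimethoxymethyl)-2-methoxyphenyl]-3-[4-(benzyloxy)-3-methoxyphenyl]propanoate; 18 dibromomethane
Product: 21 {[(3R,4S)-4-[3-(benzyloxy)-6-(dimethoxymethyl)-2-methoxyphenyl]-4-[4-(benzyloxy)-3-methoxyphenyl]-3-[(benzyloxy)methyl]but-1-yn-1-yl]oxy}triisopropylsilane, via dibromomethyl ketone 19 (not isolated), via lithium ynolate 20 (not isolated)
Conditions: 18, lithium 2,2,6,6-tetramethylpiperidide, THF, −78 °C, then 17; LiN(SiMe3)2; n-BuLi, −78 → −20 °C; i-Pr3SiCl, −78 °C → rt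
Reagents that add atoms: chlorotriisopropylsilane CC(C)[Si](Cl)(C(C)C)C(C)C
Why: Kowalski homologation stopped at the ynolate. LiCHBr2 adds to the ester; the enolate of the dibromoketone undergoes Br/Li exchange and a 1,2-shift of the C2 substituent (with retention) to give the ynolate, which the bulky silyl chloride captures on oxygen. C3 comes from 18 and C10 is the former ester carbon; the chloride is chosen over the triflate so that the acetal is not ionised.

**Step 11**
Reactants: 21 {[(3R,4S)-4-[3-(benzyloxy)-6-(dimethoxymethyl)-2-methoxyphenyl]-4-[4-(benzyloxy)-3-methoxyphenyl]-3-[(benzyloxy)methyl]but-1-yn-1-yl]oxy}triisopropylsilane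
Product: 22 4-(benzyloxy)-2-{(1S,2R)-1-[4-(benzyloxy)-3-methoxyphenyl]-2-[(benzyloxy)methyl]-4-[(triisopropylsilyl)oxy]but-3-yn-1-yl}-3-methoxybenzaldehyde
Conditions: pyridinium p-toluenesulfonate (10 mol %), acetone/H2O (20:1), 0 °C → rt; Et3N quench
Reagents that add atoms: water O
Why: Acid hydrolysis of a dimethyl acetal whose aryl ring has a para alkoxy group is expected to be orders of magnitude faster than C-protonation of the hindered silyl ynol ether. A buffered pyridinium acid in wet acetone should therefore free the formyl group and leave the siloxyalkyne intact.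

**Step 12**
Reactants: 22 4-(benzyloxy)-2-{(1S,2R)-1-[4-(benzyloxy)-3-methoxyphenyl]-2-[(benzyloxy)methyl]-4-[(triisopropylsilyl)oxy]but-3-yn-1-yl}-3-methoxybenzaldehyde
Product: 24 triisopropylsilyl (1S,2R)-7-(benzyloxy)-1-[4-(benzyloxy)-3-methoxyphenyl]-2-[(benzyloxy)methyl]-8-methoxy-1,2-dihydronaphthalene-3-carboxylate (target numbering), via oxetene 23 (not isolated)
Conditions: AgNTf2 (10 mol %), 4 Å molecular sieves, CH2Cl2 (0.02 M), 0 °C → rt
Reagents that add atoms: none
Why: Monovalent silver (AgNTf2) acts as a Lewis acid that brings the formyl group and the electron-rich alkyne together, and the nucleophilic carbon C3 of the ynol ether attacks the formyl carbon C4. The silyl ketenium centre that develops at C10 is captured by the former carbonyl oxygen to give oxetene 23, whose thermally allowed conrotatory ring opening yields the C3=C4 bond and the C10 silyl ester. The closest known reaction types are the silver-catalysed olefination of aldehydes with siloxyalkynes and the Lewis-acid intramolecular alkyne–aldehyde metathesis that gives 3-acyl-1,2-dihydronaphthalenes. Ring B closes in the C3–C4 bond-forming event as a six-membered ring, exo to both π systems (6-exo-trig at the carbonyl, 6-exo-dig at the alkyne, C10 exocyclic); the four-membered ring is transient. No stereocentre is formed: C1 and C2 are spectators, neither is enolisable in substrate or product, and the ring fixes the alkene geometry. The step needs regioselectivity (C3 and not C10 bonding to C4) and chemoselectivity (the formyl group and not the pendant arene or water as partner of the activated alkyne). The first is secured by the polarisation of the silyl ynol ether. The second is secured by the ortho formyl group being the only partner that can close an unstrained six-membered ring through C3, and by dry conditions with a silver catalyst in place of a Brønsted acid.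

**Step 13**
Reactants: 24 triisopropylsilyl (1S,2R)-7-(benzyloxy)-1-[4-(benzyloxy)-3-methoxyphenyl]-2-[(benzyloxy)methyl]-8-methoxy-1,2-dihydronaphthalene-3-carboxylate
Product: 25 {(1S,2R)-7-(benzyloxy)-1-[4-(benzyloxy)-3-methoxyphenyl]-2-[(benzyloxy)methyl]-8-methoxy-1,2-dihydronaphthalen-3-yl}methanol (target numbering)
Conditions: i-Bu2AlH, CH2Cl2, −78 → −20 °C; aq. KNaC4H4O6
Reagents that add atoms: none
Why: 1,2-Reduction of the conjugated silyl ester by the aluminium hydride gives the allylic alcohol and releases the silanol; benzyl ethers and the styrenic alkene are inert.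

**Step 14**
Reactants: 25 {(1S,2R)-7-(benzyloxy)-1-[4-(benzyloxy)-3-methoxyphenyl]-2-[(benzyloxy)methyl]-8-methoxy-1,2-dihydronaphthalen-3-yl}methanol
Product: 26 (1S,2R)-7-(benzyloxy)-1-[4-(benzyloxy)-3-methoxyphenyl]-2-[(benzyloxy)methyl]-8-methoxy-1,2-dihydronaphthalene-3-carbaldehyde (target numbering)
Conditions: MnO2, CH2Cl2, rt
Reagents that add atoms: none
Why: MnO2 oxidises allylic alcohols chemoselectively to enals under neutral conditions; over-oxidation or dehydrogenation of ring B is not expected at room temperature.

**Step 15**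
Reactants: 26 (1S,2R)-7-(benzyloxy)-1-[4-(benzyloxy)-3-methoxyphenyl]-2-[(benzyloxy)methyl]-8-methoxy-1,2-dihydronaphthalene-3-carbaldehyde
Product: 27 vitedoin A, (1S,2R)-7-hydroxy-1-(4-hydroxy-3-methoxyphenyl)-2-(hydroxymethyl)-8-methoxy-1,2-dihydronaphthalene-3-carbaldehyde (target numbering)
Conditions: BCl3, C6HMe5, CH2Cl2, −78 → −40 °C; MeOH quench
Reagents that add atoms: none
Why: BCl3 with pentamethylbenzene as a non-basic cation scavenger cleaves aryl and primary alkyl benzyl ethers at low temperature while sparing aryl methyl ethers, the enal and the ring B alkene. The scavenger prevents C-benzylation of the electron-rich rings.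

## Compound list

1 | 4-(benzyloxy)-3-methoxybenzaldehyde | COc1cc(C=O)ccc1OCc1ccccc1 | starting material
2 | 1-(benzyloxy)-4-(dimethoxymethyl)-2-methoxybenzene | COc1cc(C(OC)OC)ccc1OCc1ccccc1 | intermediate
3 | [3-(benzyloxy)-6-(dimethoxymethyl)-2-methoxyphenyl]lithium | [Li]c1c(OC)c(OCc2ccccc2)ccc1C(OC)OC | intermediate (not isolated)
4 | 3-(benzyloxy)-6-(dimethoxymethyl)-2-methoxybenzaldehyde | O=Cc1c(OC)c(OCc2ccccc2)ccc1C(OC)OC | intermediate
5 | (R)-4-benzyl-2-oxazolidinone | O=C1N[C@H](Cc2ccccc2)CO1 | starting material
6 | 2-(diethoxyphosphoryl)acetic acid | CCOP(=O)(CC(=O)O)OCC | starting material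
7 | (R)-4-benzyl-3-[2-(diethoxyphosphoryl)acetyl]oxazolidin-2-one | CCOP(=O)(CC(=O)N1[C@H](Cc2ccccc2)COC1=O)OCC | intermediate
8 | (R)-4-benzyl-3-{(E)-3-[3-(benzyloxy)-6-(dimethoxymethyl)-2-methoxyphenyl]acryloyl}oxazolidin-2-one | COc1c(OCc2ccccc2)ccc(C(OC)OC)c1/C=C/C(=O)N1[C@H](Cc2ccccc2)COC1=O | intermediate
9 | 4-bromo-2-methoxyphenol | COc1cc(Br)ccc1O | starting material
10 | 1-(benzyloxy)-4-bromo-2-methoxybenzene | COc1cc(Br)ccc1OCc1ccccc1 | intermediate
11 | [4-(benzyloxy)-3-methoxyphenyl]magnesium bromide | COc1cc([Mg]Br)ccc1OCc1ccccc1 | intermediate (not isolated)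
12 | (R)-4-benzyl-3-{(S)-3-[3-(benzyloxy)-6-(dimethoxymethyl)-2-methoxyphenyl]-3-[4-(benzyloxy)-3-methoxyphenyl]propanoyl}oxazolidin-2-one | COc1cc([C@@H](c2c(C(OC)OC)ccc(OCc3ccccc3)c2OC)CC(=O)N2[C@H](Cc3ccccc3)COC2=O)ccc1OCc1ccccc1 | intermediate
13 | sodium (Z)-enolate of 12 | [Na+].[O-]/C(=C\[C@@H](c1ccc(OCc2ccccc2)c(OC)c1)c1c(C(OC)OC)ccc(OCc2ccccc2)c1OC)N1[C@H](Cc2ccccc2)COC1=O | intermediate (not isolated)
14 | (R)-4-benzyl-3-{(2S,3S)-2-[(benzyloxy)methyl]-3-[3-(benzyloxy)-6-(dimethoxymethyl)-2-methoxyphenyl]-3-[4-(benzyloxy)-3-methoxyphenyl]propanoyl}oxazolidin-2-one | COc1cc([C@@H](c2c(C(OC)OC)ccc(OCc3ccccc3)c2OC)[C@@H](COCc2ccccc2)C(=O)N2[C@H](Cc3ccccc3)COC2=O)ccc1OCc1ccccc1 | intermediate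
15 | (2S,3S)-2-[(benzyloxy)methyl]-3-[3-(benzyloxy)-6-(dimethoxymethyl)-2-methoxyphenyl]-3-[4-(benzyloxy)-3-methoxyphenyl]propaneperoxoic acid | COc1cc([C@@H](c2c(C(OC)OC)ccc(OCc3ccccc3)c2OC)[C@@H](COCc2ccccc2)C(=O)OO)ccc1OCc1ccccc1 | intermediate (not isolated)
16 | (2S,3S)-2-[(benzyloxy)methyl]-3-[3-(benzyloxy)-6-(dimethoxymethyl)-2-methoxyphenyl]-3-[4-(benzyloxy)-3-methoxyphenyl]propanoic acid | COc1cc([C@@H](c2c(C(OC)OC)ccc(OCc3ccccc3)c2OC)[C@@H](COCc2ccccc2)C(=O)O)ccc1OCc1ccccc1 | intermediate
17 | methyl (2S,3S)-2-[(benzyloxy)methyl]-3-[3-(benzyloxy)-6-(dimethoxymethyl)-2-methoxyphenyl]-3-[4-(benzyloxy)-3-methoxyphenyl]propanoate | COc1cc([C@@H](c2c(C(OC)OC)ccc(OCc3ccccc3)c2OC)[C@@H](COCc2ccccc2)C(=O)OC)ccc1OCc1ccccc1 | intermediate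
18 | dibromomethane | BrCBr | starting material
19 | (3S,4S)-1,1-dibromo-3-[(benzyloxy)methyl]-4-[3-(benzyloxy)-6-(dimethoxymethyl)-2-methoxyphenyl]-4-[4-(benzyloxy)-3-methoxyphenyl]butan-2-one | COc1cc([C@@H](c2c(C(OC)OC)ccc(OCc3ccccc3)c2OC)[C@@H](COCc2ccccc2)C(=O)C(Br)Br)ccc1OCc1ccccc1 | intermediate (not isolated)
20 | lithium (3R,4S)-4-[3-(benzyloxy)-6-(dimethoxymethyl)-2-methoxyphenyl]-4-[4-(benzyloxy)-3-methoxyphenyl]-3-[(benzyloxy)methyl]but-1-yn-1-olate | COc1cc([C@@H](c2c(C(OC)OC)ccc(OCc3ccccc3)c2OC)[C@@H](COCc2ccccc2)C#CO[Li])ccc1OCc1ccccc1 | intermediate (not isolated)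
21 | {[(3R,4S)-4-[3-(benzyloxy)-6-(dimethoxymethyl)-2-methoxyphenyl]-4-[4-(benzyloxy)-3-methoxyphenyl]-3-[(benzyloxy)methyl]but-1-yn-1-yl]oxy}triisopropylsilane | COc1cc([C@@H](c2c(C(OC)OC)ccc(OCc3ccccc3)c2OC)[C@@H](COCc2ccccc2)C#CO[Si](C(C)C)(C(C)C)C(C)C)ccc1OCc1ccccc1 | intermediate
22 | 4-(benzyloxy)-2-{(1S,2R)-1-[4-(benzyloxy)-3-methoxyphenyl]-2-[(benzyloxy)methyl]-4-[(triisopropylsilyl)oxy]but-3-yn-1-yl}-3-methoxybenzaldehyde | COc1cc([C@@H](c2c(C=O)ccc(OCc3ccccc3)c2OC)[C@@H](COCc2ccccc2)C#CO[Si](C(C)C)(C(C)C)C(C)C)ccc1OCc1ccccc1 | intermediate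
23 | ring B-fused 4-[(triisopropylsilyl)oxy]-2H-oxete (ring O–C4–C3=C10; C1 and C2 as in 22; C4 configuration not defined) | COc1cc([C@H]2c3c(ccc(OCc4ccccc4)c3OC)C3OC(O[Si](C(C)C)(C(C)C)C(C)C)=C3[C@@H]2COCc2ccccc2)ccc1OCc1ccccc1 | intermediate (not isolated)
24 | triisopropylsilyl (1S,2R)-7-(benzyloxy)-1-[4-(benzyloxy)-3-methoxyphenyl]-2-[(benzyloxy)methyl]-8-methoxy-1,2-dihydronaphthalene-3-carboxylate | COc1cc([C@H]2c3c(ccc(OCc4ccccc4)c3OC)C=C(C(=O)O[Si](C(C)C)(C(C)C)C(C)C)[C@@H]2COCc2ccccc2)ccc1OCc1ccccc1 | intermediate
25 | {(1S,2R)-7-(benzyloxy)-1-[4-(benzyloxy)-3-methoxyphenyl]-2-[(benzyloxy)methyl]-8-methoxy-1,2-dihydronaphthalen-3-yl}methanol | COc1cc([C@H]2c3c(ccc(OCc4ccccc4)c3OC)C=C(CO)[C@@H]2COCc2ccccc2)ccc1OCc1ccccc1 | intermediate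
26 | (1S,2R)-7-(benzyloxy)-1-[4-(benzyloxy)-3-methoxyphenyl]-2-[(benzyloxy)methyl]-8-methoxy-1,2-dihydronaphthalene-3-carbaldehyde | COc1cc([C@H]2c3c(ccc(OCc4ccccc4)c3OC)C=C(C=O)[C@@H]2COCc2ccccc2)ccc1OCc1ccccc1 | intermediate
27 | vitedoin A, (1S,2R)-7-hydroxy-1-(4-hydroxy-3-methoxyphenyl)-2-(hydroxymethyl)-8-methoxy-1,2-dihydronaphthalene-3-carbaldehyde | COc1cc([C@H]2c3c(ccc(O)c3OC)C=C(C=O)[C@@H]2CO)ccc1O | target

## Step count and least certain steps

Total: 15 steps. Longest linear sequence: 13 steps (steps 1, 2, 4, 6, 7, 8, 9, 10, 11, 12, 13, 14, 15).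

**Step 12 (key step).** The most likely failure is diversion of the activated ynol ether before it engages the formyl group. Protonation by traces of HNTf2 can be followed by attack of the electron-rich pendant ring on C10 (a six-membered carbocyclisation) or by hydration to the homologous acid, because all of these nucleophiles lie within reach of the same ketenium centre. Slow turnover from binding of silver to the ether oxygens is the second risk.
Fallback (classical aldol logic in place of metathesis): it sets out from ynolate 20, generated from 17 as in step 10. Quenching 20 with HCl in EtOH (the normal end of a Kowalski ester homologation) and then brief treatment with aqueous HCl/THF to cleave the acetal would give ethyl (3S,4S)-4-[3-(benzyloxy)-6-formyl-2-methoxyphenyl]-4-[4-(benzyloxy)-3-methoxyphenyl]-3-[(benzyloxy)methyl]butanoate F1. NaOEt in EtOH should then effect intramolecular aldol condensation of C3 onto C4 with dehydration, giving the ethyl dihydronaphthalene-3-carboxylate F2. Reduction of F2 with i-Bu2AlH rejoins the route at 25.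

**Step 11.** The most likely failure is loss of the siloxyalkyne by C-protonation and hydration, or an uncontrolled acid-triggered cyclisation, while the acetal is being hydrolysed. Both groups are acid-labile and the selectivity rests only on a rate difference; if the acid is kept too weak the hydrolysis may stall.
Fallback (the acetal itself as electrophile, no free aldehyde): it sets out from 21. Catalytic Me3SiOTf in CH2Cl2 at −78 °C should ionise the acetal to the oxocarbenium ion; C3 adds, the methoxy oxygen closes onto C10 and the four-membered ring opens, with the silyl group leaving as its methyl ether. The product would be the methyl dihydronaphthalene-3-carboxylate F3, which i-Bu2AlH reduces to 25, where the route is rejoined.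

**Step 10.** The most likely failures are incomplete addition of LiCHBr2 to the hindered ester, proton abstraction at C2 followed by loss of benzyloxide, metalation of the doubly benzylic C1–H during the warm-up with excess alkyllithium, or silylation on carbon to give a silyl ketene.
Fallback (ynolate by oxidation of an acetylide): it sets out from 17. i-Bu2AlH at −78 °C gives the aldehyde (2S,3S)-2-[(benzyloxy)methyl]-3-[3-(benzyloxy)-6-(dimethoxymethyl)-2-methoxyphenyl]-3-[4-(benzyloxy)-3-methoxyphenyl]propanal F4. CBr4/PPh3/Et3N (Corey–Fuchs) gives the 1,1-dibromoalkene F5, and n-BuLi (2 equiv) converts it into the lithium acetylide F6. Oxidation of F6 with LiOOt-Bu gives ynolate 20, and i-Pr3SiCl returns the route to 21. Here C3 is the former ester carbon and C10 comes from CBr4; the constitution is the same.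

**Step 6.** The most likely failure is slow conjugate addition with eroded facial selectivity. The β-aryl group of 8 has two ortho substituents, is twisted out of the enoyl plane and shields both faces of Cβ, so the cuprate may decompose or add 1,2 before it adds 1,4.
Fallback (catalyst control, then attachment of the auxiliary): it sets out from 4. Wittig olefination with Ph3P=CHCO2Me gives methyl (E)-3-[3-(benzyloxy)-6-(dimethoxymethyl)-2-methoxyphenyl]acrylate F7. Hayashi–Miyaura arylation with [4-(benzyloxy)-3-methoxyphenyl]boronic acid F8 uses Rh(acac)(C2H4)2, the BINAP antipode that delivers the aryl group to the required face and K3PO4, in dioxane/H2O with heating that a monovalent rhodium aryl tolerates and a cuprate does not; the basic medium keeps the acetal intact. This gives methyl (S)-3-[3-(benzyloxy)-6-(dimethoxymethyl)-2-methoxyphenyl]-3-[4-(benzyloxy)-3-methoxyphenyl]propanoate F9. LiOH hydrolysis (AcOH work-up) gives the acid F10, and t-BuCOCl/Et3N followed by 5 and LiCl rejoins the route at 12.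

**Step 15.** The most likely failure is Lewis-acid damage while the slowest ether (the primary alkyl benzyl ether at C9) is being cleaved: loss of the C8 methyl group next to the boron phenolate, chloride addition to the enal, or acid-promoted dehydration and aromatisation of the hydroxy enal.
Fallback (exchange of benzyl for silyl ethers while the molecule still has no alkene or alkyne): it sets out from 17. Hydrogenolysis (H2, Pd(OH)2/C, EtOAc/MeOH) gives methyl (2S,3S)-3-[6-(dimethoxymethyl)-3-hydroxy-2-methoxyphenyl]-3-(4-hydroxy-3-methoxyphenyl)-2-(hydroxymethyl)propanoate F11, and TBSCl/imidazole in DMF gives its tris(tert-butyldimethylsilyl) ether F12. Steps 10 to 14 applied to F12 would give the siloxyalkyne acetal F13, the aldehyde F14, the cyclised silyl ester F15, the allylic alcohol F16 and the enal F17. HF·pyridine in THF/pyridine then removes the three silyl ethers from F17 and arrives at 27.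

## Further compounds

F1 | step 12 | ethyl (3S,4S)-4-[3-(benzyloxy)-6-formyl-2-methoxyphenyl]-4-[4-(benzyloxy)-3-methoxyphenyl]-3-[(benzyloxy)methyl]butanoate | COc1cc([C@@H](c2c(C=O)ccc(OCc3ccccc3)c2OC)[C@@H](COCc2ccccc2)CC(=O)OCC)ccc1OCc1ccccc1
F2 | step 12 | ethyl (1S,2R)-7-(benzyloxy)-1-[4-(benzyloxy)-3-methoxyphenyl]-2-[(benzyloxy)methyl]-8-methoxy-1,2-dihydronaphthalene-3-carboxylate | COc1cc([C@H]2c3c(ccc(OCc4ccccc4)c3OC)C=C(C(=O)OCC)[C@@H]2COCc2ccccc2)ccc1OCc1ccccc1
F3 | step 11 | methyl (1S,2R)-7-(benzyloxy)-1-[4-(benzyloxy)-3-methoxyphenyl]-2-[(benzyloxy)methyl]-8-methoxy-1,2-dihydronaphthalene-3-carboxylate | COc1cc([C@H]2c3c(ccc(OCc4ccccc4)c3OC)C=C(C(=O)OC)[C@@H]2COCc2ccccc2)ccc1OCc1ccccc1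
F4 | step 10 | (2S,3S)-2-[(benzyloxy)methyl]-3-[3-(benzyloxy)-6-(dimethoxymethyl)-2-methoxyphenyl]-3-[4-(benzyloxy)-3-methoxyphenyl]propanal | COc1cc([C@@H](c2c(C(OC)OC)ccc(OCc3ccccc3)c2OC)[C@@H](COCc2ccccc2)C=O)ccc1OCc1ccccc1
F5 | step 10 | (3R,4S)-1,1-dibromo-3-[(benzyloxy)methyl]-4-[3-(benzyloxy)-6-(dimethoxymethyl)-2-methoxyphenyl]-4-[4-(benzyloxy)-3-methoxyphenyl]but-1-ene | COc1cc([C@@H](c2c(C(OC)OC)ccc(OCc3ccccc3)c2OC)[C@@H](COCc2ccccc2)C=C(Br)Br)ccc1OCc1ccccc1
F6 | step 10 | lithium acetylide of the corresponding but-1-yne (C1 and C2 as in 21) | COc1cc([C@@H](c2c(C(OC)OC)ccc(OCc3ccccc3)c2OC)[C@@H](COCc2ccccc2)C#C[Li])ccc1OCc1ccccc1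
F7 | step 6 | methyl (E)-3-[3-(benzyloxy)-6-(dimethoxymethyl)-2-methoxyphenyl]acrylate | COC(=O)/C=C/c1c(OC)c(OCc2ccccc2)ccc1C(OC)OC
F8 | step 6 | [4-(benzyloxy)-3-methoxyphenyl]boronic acid | COc1cc(B(O)O)ccc1OCc1ccccc1
F9 | step 6 | methyl (S)-3-[3-(benzyloxy)-6-(dimethoxymethyl)-2-methoxyphenyl]-3-[4-(benzyloxy)-3-methoxyphenyl]propanoate | COc1cc([C@@H](c2c(C(OC)OC)ccc(OCc3ccccc3)c2OC)CC(=O)OC)ccc1OCc1ccccc1
F10 | step 6 | (S)-3-[3-(benzyloxy)-6-(dimethoxymethyl)-2-methoxyphenyl]-3-[4-(benzyloxy)-3-methoxyphenyl]propanoic acid | COc1cc([C@@H](c2c(C(OC)OC)ccc(OCc3ccccc3)c2OC)CC(=O)O)ccc1OCc1ccccc1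
F11 | step 15 | methyl (2S,3S)-3-[6-(dimethoxymethyl)-3-hydroxy-2-methoxyphenyl]-3-(4-hydroxy-3-methoxyphenyl)-2-(hydroxymethyl)propanoate | COc1cc([C@@H](c2c(C(OC)OC)ccc(O)c2OC)[C@@H](CO)C(=O)OC)ccc1O
F12 | step 15 | tris(tert-butyldimethylsilyl) ether of F11 | COc1cc([C@@H](c2c(C(OC)OC)ccc(O[Si](C)(C)C(C)(C)C)c2OC)[C@@H](CO[Si](C)(C)C(C)(C)C)C(=O)OC)ccc1O[Si](C)(C)C(C)(C)C
F13 | step 15 | tris(tert-butyldimethylsilyl) analogue of 21 | COc1cc([C@@H](c2c(C(OC)OC)ccc(O[Si](C)(C)C(C)(C)C)c2OC)[C@@H](CO[Si](C)(C)C(C)(C)C)C#CO[Si](C(C)C)(C(C)C)C(C)C)ccc1O[Si](C)(C)C(C)(C)C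
F14 | step 15 | tris(tert-butyldimethylsilyl) analogue of 22 | COc1cc([C@@H](c2c(C=O)ccc(O[Si](C)(C)C(C)(C)C)c2OC)[C@@H](CO[Si](C)(C)C(C)(C)C)C#CO[Si](C(C)C)(C(C)C)C(C)C)ccc1O[Si](C)(C)C(C)(C)C
F15 | step 15 | tris(tert-butyldimethylsilyl) analogue of 24 | COc1cc([C@H]2c3c(ccc(O[Si](C)(C)C(C)(C)C)c3OC)C=C(C(=O)O[Si](C(C)C)(C(C)C)C(C)C)[C@@H]2CO[Si](C)(C)C(C)(C)C)ccc1O[Si](C)(C)C(C)(C)C
F16 | step 15 | tris(tert-butyldimethylsilyl) analogue of 25 | COc1cc([C@H]2c3c(ccc(O[Si](C)(C)C(C)(C)C)c3OC)C=C(CO)[C@@H]2CO[Si](C)(C)C(C)(C)C)ccc1O[Si](C)(C)C(C)(C)C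
F17 | step 15 | tris(tert-butyldimethylsilyl) ether of 27 | COc1cc([C@H]2c3c(ccc(O[Si](C)(C)C(C)(C)C)c3OC)C=C(C=O)[C@@H]2CO[Si](C)(C)C(C)(C)C)ccc1O[Si](C)(C)C(C)(C)C
A1 | alternative 1 | (1S,2R)-2-{[(tert-butyldimethylsilyl)oxy]methyl}-1-{4-[(tert-butyldimethylsilyl)oxy]-3-methoxyphenyl}-7-hydroxy-8-methoxy-1,2-dihydronaphthalene-3-carbaldehyde | COc1cc([C@H]2c3c(ccc(O)c3OC)C=C(C=O)[C@@H]2CO[Si](C)(C)C(C)(C)C)ccc1O[Si](C)(C)C(C)(C)C
A2 | alternative 1 | (2E,3R,4S)-3-{[(tert-butyldimethylsilyl)oxy]methyl}-4-{4-[(tert-butyldimethylsilyl)oxy]-3-methoxyphenyl}-2-(furan-2-ylmethylidene)-6-methoxyhex-5-ynal | O=C/C(=C/c1ccco1)[C@H](CO[Si](C)(C)C(C)(C)C)[C@H](C#COC)c1ccc(O[Si](C)(C)C(C)(C)C)c(OC)c1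
A3 | alternative 2 | 1,2-trans aryl dihydronaphthalene lactone, bis(tert-butyldimethylsilyl) ether (C1 S, C2 R in target numbering) | COc1cc([C@H]2c3c(ccc(O[Si](C)(C)C(C)(C)C)c3OC)C=C4C(=O)OC[C@H]24)ccc1O[Si](C)(C)C(C)(C)C
A4 | alternative 2 | (E)-3-{[4-(tert-butyldimethylsilyloxy)-2-(diazo{4-[(tert-butyldimethylsilyl)oxy]-3-methoxyphenyl}methyl)-3-methoxyphenyl]methylidene}oxolan-2-one | [N-]=[N+]=C(c1ccc(O[Si](C)(C)C(C)(C)C)c(OC)c1)c1c(OC)c(O[Si](C)(C)C(C)(C)C)ccc1/C=C1\CCOC1=O
A5 | alternative 3 | (1S,2R)-7-[(tert-butyldimethylsilyl)oxy]-1-(4-hydroxy-3-methoxyphenyl)-8-methoxy-1,2-dihydronaphthalene-2,3-dicarbaldehyde | COc1cc([C@H]2c3c(ccc(O[Si](C)(C)C(C)(C)C)c3OC)C=C(C=O)[C@@H]2C=O)ccc1O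
A6 | alternative 3 | 4-[(tert-butyldimethylsilyl)oxy]-3-methoxy-2-[(3-methoxy-4-oxocyclohexa-2,5-dien-1-ylidene)methyl]benzaldehyde (alkene geometry not defined) | O=Cc1ccc(O[Si](C)(C)C(C)(C)C)c(OC)c1C=C1C=CC(=O)C(OC)=C1
A7 | alternative 3 | succinaldehyde | O=CCCC=O
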